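**Retrosynthetic overview**
1. The target comes from a tertiary C4 carbinol triacetate by a final loss of water to C3=C4. That carbinol comes from a C9,C10-epoxide (source of 9-OH and the 10-methylene) of a trans-hydroazulene-4,6-diol.
2. H-5 and 6-OH come from a silicon-tethered syn hydrosilylation/oxidation of C5=C6. The tether hangs on the C4 carbinol made by MeLi addition to a bicyclic dienone.
3. Key step: both carbocycles form from one acyclic vinyl diazoketone. Intramolecular cyclopropanation closes ring A (five-membered) plus a cyclopropane. An in-flask divinylcyclopropane rearrangement then gives ring B (seven-membered). This sets C1 and C7.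
4. The vinyl diazoketone comes from diazo aldol/dehydration of a dienyl diazoketone (fragment B, from methyl 4-oxobutanoate by two Wittig reactions) with the side-chain aldehyde (fragment A).
5. Fragment A comes from a syn-aldol of hydroxyacetone with prenal (C12, C13), a formylolefination, and an iminium-catalysed conjugate reduction (C11).

Assumption: the SMILES is taken literally (1R,5S,6R,7S,9R,11R,12S,13S, so H-1 and H-5 are anti and the bicycle is trans-fused); dictyol numbering is used (C1/C5 ring fusion, C4 methyl-bearing olefin carbon, C6 carbinol, C7 side-chain carbon, C9 acetoxy carbon, C10 methylene-bearing carbon, C11–C15 side chain); "top" is the face carrying H-1, H-6, H-7 and 9-O, and "bottom" carries H-5, 6-O and the side chain.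

Step 1
Reactants: 1 3-methylbut-2-enal (prenal); 2 hydroxyacetone
Product: 3 (3R,4S)-3,4-dihydroxy-6-methylhept-5-en-2-one
Conditions: O-tert-butyl-L-threonine (20 mol %), NMP, 4 °C, 48 h (5 equiv of 2)
Reagents that add atoms: none
Why: Primary-amine (enamine) catalysed direct syn-aldol addition, in which the hydrogen-bonded Z-enamine formed at the hydroxylated carbon of 2 attacks one aldehyde face and sets C12 and C13 together as the syn diol.

Step 2
Reactants: 3
Product: 4 1-[(4R,5S)-2,2-dimethyl-5-(2-methylprop-1-enyl)-1,3-dioxolan-4-yl]ethanone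
Conditions: Me2C(OMe)2, PPTS (5 mol %), CH2Cl2, 23 °C
Reagents that add atoms: 2,2-dimethoxypropane, COC(C)(C)OC
Why: Acid-catalysed transacetalisation locks the syn diol as the favoured trans-dioxolane without touching either stereocentre.

Step 3
Reactants: 4
Product: 6 (2E)-3-[(4S,5S)-2,2-dimethyl-5-(2-methylprop-1-enyl)-1,3-dioxolan-4-yl]but-2-enal (E/Z mixture usable), via azadiene 5 (not isolated)
Conditions: (EtO)2P(O)CH=CHNH(c-C6H11), NaH, THF, 0 to 23 °C; then oxalic acid, H2O/THF, 23 °C
Reagents that add atoms: diethyl [(E)-2-(cyclohexylamino)ethenyl]phosphonate, CCOP(=O)(OCC)/C=C/NC1CCCCC1; water, O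
Why: Horner–Wadsworth–Emmons formylolefination, in which the metallated enamine phosphonate adds to the activated alpha-alkoxy ketone and loses diethyl phosphate to give an unsaturated imine that mild acid hydrolyses to the enal, with the trans-dioxolane being the stable C12 epimer so that base cannot erode it.

Step 4
Reactants: 6
Product: 7 (3R)-3-[(4S,5S)-2,2-dimethyl-5-(2-methylprop-1-enyl)-1,3-dioxolan-4-yl]butanal (fragment A)
Conditions: (S)-2-tert-butyl-3-methylimidazolidin-4-one trichloroacetate (20 mol %), diethyl Hantzsch ester (1.2 equiv), CHCl3, −30 °C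
Reagents that add atoms: none
Why: Iminium-catalysed transfer hydrogenation, in which the E and Z iminium ions interconvert and only the one with the exposed face accepts hydride at C11, so the catalyst sets (11R) and no other olefin is touched.

Step 5
Reactants: 8 methyl 4-oxobutanoate
Product: 9 methyl (4E)-5-methyl-6-oxohex-4-enoate
Conditions: Ph3P=C(CH3)CHO, CH2Cl2, 40 °C
Reagents that add atoms: 2-(triphenylphosphoranylidene)propanal, CC(C=O)=P(c1ccccc1)(c1ccccc1)c1ccccc1
Why: Wittig olefination with a stabilised ylide gives the E-trisubstituted enal, which fixes the C1=C10 geometry.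

Step 6
Reactants: 9
Product: 10 methyl (4E)-5-methylhepta-4,6-dienoate
Conditions: Ph3PCH3Br, KOtBu, THF, −78 to 0 °C
Reagents that add atoms: methyltriphenylphosphonium bromide, C[P+](c1ccccc1)(c1ccccc1)c1ccccc1.[Br-]
Why: Wittig methylenation of the aldehyde, which is much faster than attack on the ester, completes the E-diene.

Step 7
Reactants: 10
Product: 11 (4E)-5-methylhepta-4,6-dienoic acid
Conditions: LiOH, THF/H2O, 23 °C; then 1 M HCl
Reagents that add atoms: lithium hydroxide, [Li+].[OH-]
Why: Ester saponification leaves the non-conjugated diene unchanged.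

Step 8
Reactants: 11
Product: 13 (5E)-1-diazo-6-methylocta-5,7-dien-2-one (fragment B), via acid chloride 12 (not isolated)
Conditions: (COCl)2, DMF (cat.), CH2Cl2, 0 °C, evaporate; then TMSCHN2 (2.2 equiv), THF/MeCN, 0 °C
Reagents that add atoms: (trimethylsilyl)diazomethane, C[Si](C)(C)C=[N+]=[N-]
Why: Arndt–Eistert-type acylation of a diazomethane equivalent by the acid chloride, followed by loss of the silyl group, gives the terminal diazoketone.

Step 9
Reactants: 13; 7
Product: 14 (3E,11R)-8-diazo-11-[(4S,5S)-2,2-dimethyl-5-(2-methylprop-1-enyl)-1,3-dioxolan-4-yl]-9-hydroxy-3-methyldodeca-1,3-dien-7-one (C6 carbinol epimers)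
Conditions: DBU (0.3 equiv), MeCN, 23 °C
Reagents that add atoms: none
Why: Base-catalysed diazo aldol addition, in which DBU reversibly removes the acidic diazo C–H of 13 and the carbanion adds to aldehyde 7, the new carbinol centre being erased in step 10.

Step 10
Reactants: 14
Product: 16 (3E,9E,11R)-8-diazo-11-[(4S,5S)-2,2-dimethyl-5-(2-methylprop-1-enyl)-1,3-dioxolan-4-yl]-3-methyldodeca-1,3,9-trien-7-one, via trifluoroacetate 15 (not isolated)
Conditions: (CF3CO)2O, Et3N, CH2Cl2, 0 °C; used at once
Reagents that add atoms: none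
Why: Acylation and amine-induced elimination (diazo-assisted ionisation at C6, then loss of a C7 proton) gives the conjugated vinyl diazoketone as the less strained E olefin that step 11 requires.

Step 11 (key step)
Reactants: 16
Product: 18 hydroazulenone (bicyclo[5.3.0]deca-5,9-dien-4-one in dictyol numbering; 10-methyl; acetonide side chain at C7 on the bottom face; H-1 and H-7 both top), via divinylcyclopropane 17 (not isolated)
Conditions: Rh2(DOSP)4 (1 mol %, whichever enantiomer delivers 18), hexanes, slow addition at −40 °C, then 23 to 50 °C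
Reagents that add atoms: none
Why: Tandem intramolecular cyclopropanation/divinylcyclopropane (Cope) rearrangement, in which loss of N2 at the chiral dirhodium tetraprolinate gives a donor/acceptor vinylcarbene that adds to the proximal C1=C10 bond (closing ring A and the cyclopropane and setting C1 under catalyst control), the E-diene places the C10 vinyl cis to the C5 alkenyl group so that 17 rearranges through the obligatory boat transition state to ring B, and the E C6=C7 geometry is translated into H-7 cis to H-1.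

Step 12
Reactants: 18
Product: 20 C4 tertiary allylic dimethylsilyl ether (4-CH3 top; 4-OSiHMe2 bottom), via lithium alkoxide 19 (not isolated)
Conditions: MeLi (1.2 equiv), Et2O, −78 °C; then Me2SiHCl (3 equiv), Et3N, −78 to 0 °C
Reagents that add atoms: methyllithium, [Li]C; chlorodimethylsilane, C[SiH](C)Cl
Why: 1,2-Addition of MeLi to the enone from the top face, because ring B hangs below ring A through C10, puts the C4 oxygen on the bottom face, and silylation of the alkoxide in the same flask installs the Si–H tether.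

Step 13
Reactants: 20
Product: 22 trans-hydroazulene-4,6-diol (H-5 bottom; 6-OH bottom; 4-OH bottom; C9=C10 and side chain unchanged), via oxasilolane 21 (not isolated)
Conditions: Pt2(dvtms)3 (0.5 mol %), toluene, 23 to 60 °C; then 30 % H2O2, KF, KHCO3, THF/MeOH, 23 °C
Reagents that add atoms: hydrogen peroxide, OO
Why: Tamao-type intramolecular 5-endo hydrosilylation followed by Tamao–Fleming oxidation, in which the tether delivers Si to C6 and H to C5 in a syn fashion on the bottom face where O-4 sits (setting the trans ring fusion and C6 against the steric bias of the side chain) and C–Si is replaced by C–OH with retention.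

Step 14
Reactants: 22
Product: 23 9,10-epoxide (epoxide oxygen on the top face)
Conditions: mCPBA (1.0 equiv), NaHCO3, CH2Cl2, −20 °C
Reagents that add atoms: 3-chloroperoxybenzoic acid, OOC(=O)c1cccc(Cl)c1
Why: Prilezhaev epoxidation of the more electron-rich ring olefin (the side-chain olefin is deactivated by its allylic C–O bond and shielded by the dioxolane), with attack from the top because in the chair-like cycloheptene with axial H-5 the ring carbons and the C7 chain fold under the bottom face, which sets C9.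

Step 15
Reactants: 23
Product: 24 4,6,9-triol with 10-exomethylene (9-OH top)
Conditions: LiNEt2 (6 equiv), Et2O/hexane, 0 to 35 °C; then H2O
Reagents that add atoms: none
Why: Base-induced epoxide-to-allylic-alcohol isomerisation (Crandall–Rickborn syn beta-elimination), in which the amide bound to the epoxide oxygen removes a proton from the least hindered C10 methyl group so that C10–O breaks while the C9–O stereocentre is untouched.

Step 16
Reactants: 24
Product: 25 4,6,9,12,13-pentaol
Conditions: AcOH/H2O/THF (3:1:1), 40 °C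
Reagents that add atoms: none
Why: Mild acetal hydrolysis frees the side-chain diol under conditions that neither the unactivated tertiary carbinol nor the allylic alcohols ionise.

Step 17
Reactants: 25
Product: 26 9,12,13-triacetate with free 6-OH and free tertiary 4-OH
Conditions: Ac2O (3.5 equiv), pyridine, 0 to 23 °C (no DMAP)
Reagents that add atoms: acetic anhydride, CC(=O)OC(C)=O
Why: Sterically differentiated acetylation, in which the three accessible secondary alcohols react while the tertiary 4-OH and the 6-OH (wedged between the ring fusion and the branched C7 chain) stay free.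

Step 18
Reactants: 26
Product: 27 target CNP0194318.1
Conditions: Ph2S[OC(CF3)2Ph]2 (1.3 equiv), CH2Cl2, −40 to 0 °C
Reagents that add atoms: none
Why: Martin sulfurane dehydration, in which the tertiary C4 alkoxysulfurane eliminates far faster than the hindered 6-OH reacts, H-5 is cis to the leaving group and buried, and an exocyclic olefin on a cyclopentane is disfavoured, so loss of an anti C3 proton gives the endocyclic C3=C4 bond.

**Compound list**
1 | 3-methylbut-2-enal | CC(C)=CC=O | starting material
2 | hydroxyacetone | CC(=O)CO | starting material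
3 | (3R,4S)-3,4-dihydroxy-6-methylhept-5-en-2-one | CC(=O)[C@H](O)[C@H](C=C(C)C)O | intermediate
4 | 1-[(4R,5S)-2,2-dimethyl-5-(2-methylprop-1-enyl)-1,3-dioxolan-4-yl]ethanone | CC(=O)[C@@H]1OC(C)(C)O[C@H]1C=C(C)C | intermediate
5 | N-cyclohexyl imine of 6 (azadiene) | C1CCCCC1N=C/C=C(\C)[C@@H]2OC(C)(C)O[C@H]2C=C(C)C | intermediate
6 | (2E)-3-[(4S,5S)-dioxolanyl]but-2-enal (E shown) | O=C/C=C(\C)[C@@H]1OC(C)(C)O[C@H]1C=C(C)C | intermediate
7 | (3R)-3-[(4S,5S)-dioxolanyl]butanal, fragment A | O=CC[C@@H](C)[C@@H]1OC(C)(C)O[C@H]1C=C(C)C | intermediate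
8 | methyl 4-oxobutanoate | COC(=O)CCC=O | starting material
9 | methyl (4E)-5-methyl-6-oxohex-4-enoate | COC(=O)CC/C=C(\C)C=O | intermediate
10 | methyl (4E)-5-methylhepta-4,6-dienoate | COC(=O)CC/C=C(\C)C=C | intermediate
11 | (4E)-5-methylhepta-4,6-dienoic acid | OC(=O)CC/C=C(\C)C=C | intermediate
12 | (4E)-5-methylhepta-4,6-dienoyl chloride | ClC(=O)CC/C=C(\C)C=C | intermediate
13 | (5E)-1-diazo-6-methylocta-5,7-dien-2-one, fragment B | [N-]=[N+]=CC(=O)CC/C=C(\C)C=C | intermediate
14 | beta-hydroxy diazoketone (C6 epimers) | C=C/C(C)=C/CCC(=O)C(=[N+]=[N-])C(O)C[C@@H](C)[C@@H]1OC(C)(C)O[C@H]1C=C(C)C | intermediate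
15 | C6 trifluoroacetate of 14 | C=C/C(C)=C/CCC(=O)C(=[N+]=[N-])C(OC(=O)C(F)(F)F)C[C@@H](C)[C@@H]1OC(C)(C)O[C@H]1C=C(C)C | intermediate
16 | (E)-vinyl diazoketone | C=C/C(C)=C/CCC(=O)C(=[N+]=[N-])/C=C/[C@@H](C)[C@@H]1OC(C)(C)O[C@H]1C=C(C)C | intermediate
17 | cis-divinylcyclopropane (6-methyl-6-vinyl-1-alkenylbicyclo[3.1.0]hexan-2-one; vinyl exo) | C[C@]1(C=C)[C@@H]2CCC(=O)[C@]12/C=C/[C@@H](C)[C@@H]3OC(C)(C)O[C@H]3C=C(C)C | intermediate
18 | hydroazulenone (4-oxo; C5=C6; C9=C10; H-1 and H-7 top) | CC1=CC[C@@H]([C@@H](C)[C@@H]3OC(C)(C)O[C@H]3C=C(C)C)C=C2C(=O)CC[C@@H]12 | intermediate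
19 | lithium C4 alkoxide (O bottom) | CC1=CC[C@@H]([C@@H](C)[C@@H]3OC(C)(C)O[C@H]3C=C(C)C)C=C2[C@@](C)([O-])CC[C@@H]12.[Li+] | intermediate
20 | C4 dimethylsilyl ether | CC1=CC[C@@H]([C@@H](C)[C@@H]3OC(C)(C)O[C@H]3C=C(C)C)C=C2[C@@](C)(O[SiH](C)C)CC[C@@H]12 | intermediate
21 | oxasilolane (O4–SiMe2–C6; H-5 and Si bottom) | CC1=CC[C@@H]([C@@H](C)[C@@H]4OC(C)(C)O[C@H]4C=C(C)C)[C@@H]3[C@@H]2[C@@](C)(O[Si]3(C)C)CC[C@@H]12 | intermediate
22 | trans-hydroazulene-4,6-diol | CC1=CC[C@@H]([C@@H](C)[C@@H]4OC(C)(C)O[C@H]4C=C(C)C)[C@@H](O)[C@@H]2[C@@](C)(O)CC[C@@H]12 | intermediate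
23 | 9,10-epoxide (O top) | C[C@@]12O[C@@H]1C[C@@H]([C@@H](C)[C@@H]4OC(C)(C)O[C@H]4C=C(C)C)[C@@H](O)[C@@H]3[C@@](C)(O)CC[C@@H]23 | intermediate
24 | 4,6,9-triol with 10-exomethylene | C=C1[C@H](O)C[C@@H]([C@@H](C)[C@@H]4OC(C)(C)O[C@H]4C=C(C)C)[C@@H](O)[C@@H]2[C@@](C)(O)CC[C@@H]12 | intermediate
25 | 4,6,9,12,13-pentaol | C=C1[C@H](O)C[C@@H]([C@@H](C)[C@H](O)[C@H](C=C(C)C)O)[C@@H](O)[C@@H]2[C@@](C)(O)CC[C@@H]12 | intermediate
26 | 9,12,13-triacetate, 4,6-diol | C=C1[C@H](OC(C)=O)C[C@@H]([C@@H](C)[C@H](OC(C)=O)[C@H](C=C(C)C)OC(C)=O)[C@@H](O)[C@@H]2[C@@](C)(O)CC[C@@H]12 | intermediate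
27 | CNP0194318.1 | C=C1[C@H](OC(C)=O)C[C@@H]([C@@H](C)[C@H](OC(C)=O)[C@H](C=C(C)C)OC(C)=O)[C@@H](O)[C@@H]2C(C)=CC[C@@H]12 | target

**Totals:** 18 steps. The longest linear sequence is 14 steps (steps 1–4 or 5–8, then 9–18).

**Steps most likely to fail**

*Step 11.* The alkyl-substituted vinyl diazoketone can close to a pyrazole before it meets the catalyst. Face selection by the dirhodium prolinate is not proven for an all-carbon ketone tether. The fallback sets out from 7 and comes back at 17.
- Aldehyde 7 is joined to commercial cyclopent-2-enone in a Morita–Baylis–Hillman reaction (PBu3, phenol, THF) to give the 2-(1-hydroxyalkyl)cyclopentenone F1.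
- MsCl/Et3N converts this into the allylic mesylate F2, and DBU eliminates it to the cross-conjugated 2-[(E)-alkenyl]cyclopentenone F3.
- Michael-initiated ring closure with the ylide from but-3-en-2-yl(diphenyl)sulfonium tetrafluoroborate and KOtBu builds the methyl/vinyl cyclopropane on a ring A that is already in place. This gives 17, which rearranges to 18 as before.
- No diazo compound is needed. The C1 diastereomers are separated at 18, or a chiral sulfide is used.

*Step 13.* The tethered hydrosilylation has to form an oxasilolane trans-fused to ring A and to place silicon next to the bulky C7 chain. It may stall or add on the wrong face. The fallback sets out from 14 and comes back at 22, and it brings the C6 oxygen in as a ketone.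
- Rh2(OAc)4 turns 14 by 1,2-hydride shift into the 1,3-diketone F4, and p-acetamidobenzenesulfonyl azide/Et3N gives the 2-diazo-1,3-diketone F5.
- The robust acceptor/acceptor carbene (Rh2(OAc)4, or CuOTf with a bis(oxazoline)) closes the acylcyclopropane F6.
- LDA/TBSCl on the acyl side gives the (Z)-silyl enol ether F7, which undergoes the siloxy-Cope rearrangement to the siloxy dienone F8.
- MeLi adds from the top face to give the tertiary alcohol F9, and TBAF/AcOH frees the beta-hydroxy ketone F10. Its C5 centre is now alpha to the C6 ketone with no beta,gamma-olefin present, so it is equilibrated to the trans fusion.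
- LiBH(s-Bu)3 attacks anti to the C7 chain and gives 22.

*Step 18.* An ionising tertiary centre may lose H-5 (tetrasubstituted olefin) or a methyl proton, and the free 6-OH may interfere. The fallback sets out from 24 and comes back at 27. It moves the dehydration ahead of deprotection and runs it as a strict anti elimination.
- TESOTf/2,6-lutidine protects both secondary alcohols of 24 to give the 6,9-bis(triethylsilyl) ether F11.
- SOCl2/pyridine (−20 °C) eliminates the C4 chlorosulfite. Only an anti proton can leave, and H-5 is syn, so the product is the C3=C4 olefin F12.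
- AcOH/H2O/THF removes both silyl groups and the acetonide to give the 6,9,12,13-tetraol F13.
- The sterically differentiated acetylation of step 17 then becomes the last step and gives 27.

**Further compounds**
F1 | step 11 | 2-(1-hydroxyalkyl)cyclopent-2-enone (Baylis–Hillman adduct of 7) | O=C1CCC=C1C(O)C[C@@H](C)[C@@H]2OC(C)(C)O[C@H]2C=C(C)C
F2 | step 11 | mesylate of F1 | O=C1CCC=C1C(OS(C)(=O)=O)C[C@@H](C)[C@@H]2OC(C)(C)O[C@H]2C=C(C)C
F3 | step 11 | 2-[(E)-alkenyl]cyclopent-2-enone | O=C1CCC=C1/C=C/[C@@H](C)[C@@H]2OC(C)(C)O[C@H]2C=C(C)C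
F4 | step 13 | acyclic 1,3-diketone | C=C/C(C)=C/CCC(=O)CC(=O)C[C@@H](C)[C@@H]1OC(C)(C)O[C@H]1C=C(C)C
F5 | step 13 | 2-diazo-1,3-diketone | C=C/C(C)=C/CCC(=O)C(=[N+]=[N-])C(=O)C[C@@H](C)[C@@H]1OC(C)(C)O[C@H]1C=C(C)C
F6 | step 13 | 1-acyl-6-methyl-6-vinylbicyclo[3.1.0]hexan-2-one | C[C@]1(C=C)[C@@H]2CCC(=O)[C@]12C(=O)C[C@@H](C)[C@@H]3OC(C)(C)O[C@H]3C=C(C)C
F7 | step 13 | (Z)-silyl enol ether of F6 | C[C@]1(C=C)[C@@H]2CCC(=O)[C@]12/C(O[Si](C)(C)C(C)(C)C)=C/[C@@H](C)[C@@H]3OC(C)(C)O[C@H]3C=C(C)C
F8 | step 13 | 6-siloxy hydroazulenone | CC1=CC[C@@H]([C@@H](C)[C@@H]3OC(C)(C)O[C@H]3C=C(C)C)C(O[Si](C)(C)C(C)(C)C)=C2C(=O)CC[C@@H]12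
F9 | step 13 | C4 tertiary alcohol of F8 | CC1=CC[C@@H]([C@@H](C)[C@@H]3OC(C)(C)O[C@H]3C=C(C)C)C(O[Si](C)(C)C(C)(C)C)=C2[C@@](C)(O)CC[C@@H]12
F10 | step 13 | trans-fused 4-hydroxy-6-ketone | CC1=CC[C@@H]([C@@H](C)[C@@H]3OC(C)(C)O[C@H]3C=C(C)C)C(=O)[C@@H]2[C@@](C)(O)CC[C@@H]12
F11 | step 18 | 6,9-bis(triethylsilyl) ether of 24 | C=C1[C@H](O[Si](CC)(CC)CC)C[C@@H]([C@@H](C)[C@@H]4OC(C)(C)O[C@H]4C=C(C)C)[C@@H](O[Si](CC)(CC)CC)[C@@H]2[C@@](C)(O)CC[C@@H]12
F12 | step 18 | C3=C4 olefin, fully protected | C=C1[C@H](O[Si](CC)(CC)CC)C[C@@H]([C@@H](C)[C@@H]4OC(C)(C)O[C@H]4C=C(C)C)[C@@H](O[Si](CC)(CC)CC)[C@@H]2C(C)=CC[C@@H]12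
F13 | step 18 | 6,9,12,13-tetraol | C=C1[C@H](O)C[C@@H]([C@@H](C)[C@H](O)[C@H](C=C(C)C)O)[C@@H](O)[C@@H]2C(C)=CC[C@@H]12
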